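## Retrosynthetic overview

- End game: the C8=C17 methylene comes from Wittig methylenation of a Δ6-8-ketone. C6=C7 comes from dehydrogenation of the saturated 8-ketone, and the acetate is placed on O18. All three operations start from one bicyclic 17-nor-8-oxo alcohol.
- Key disconnection: C9–C11, made by a boron-to-carbon 1,2-shift. One partner is an open-chain epoxy diazoketone (C1–C10, C18–C20). The other is a B-alkyl-9-BBN that carries the complete (E)-enoate side chain (C11–C16, OMe).
- The boron enolate formed in that shift ends, in the same flask, an oxirane-initiated cation–olefin bicyclisation. Ring A closes first (C4–C5), ring B second (C9–C10), and C4, C5, C9 and C10 are all set here.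
- Enabling feature: C9 lies between quaternary C10 and C8, and the exocyclic methylene C8=C17 of ring B is a masked ketone. C9 can therefore be first a diazo carbon and then an enolate carbon. The C18 oxygen on quaternary C4 of ring A is the oxygen of a 2-methyloxirane initiator.
- Fragments: the diazoketone comes from (E)-geranylacetone (asymmetric epoxidation sets C4). The borane comes from methyl acetoacetate.

Key step: step 10

Remark: labdane numbering (C1–C20) is used for open-chain and bicyclic compounds alike, and commercial geranylacetone is taken as the geometrically pure (E)-isomer.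

## Route

Step 1
Reactants: 1 (E)-geranylacetone
Product: 2 (5E,9E)-11-hydroxy-6,10-dimethylundeca-5,9-dien-2-one
Conditions: SeO2 (cat.), t-BuOOH, salicylic acid (cat.), CH2Cl2, 0 °C → rt
Reagents that add atoms: tert-butyl hydroperoxide, CC(C)(C)OO
Why: The SeO2-catalysed allylic hydroxylation (ene reaction, then [2,3]-sigmatropic shift) should pick the terminal isopropylidene group and oxidise only its (E)-methyl group, giving the (E)-allylic alcohol whose CH2OH carbon becomes C18.

Step 2
Reactants: 2 (5E,9E)-11-hydroxy-6,10-dimethylundeca-5,9-dien-2-one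
Product: 3 (5E)-8-[(2R,3R)-3-(hydroxymethyl)-3-methyloxiran-2-yl]-6-methyloct-5-en-2-one
Conditions: Ti(Oi-Pr)4 (cat.), D-(−)-diethyl tartrate (cat.), t-BuOOH, 4 Å MS, CH2Cl2, −20 °C
Reagents that add atoms: tert-butyl hydroperoxide, CC(C)(C)OO
Why: The Katsuki–Sharpless asymmetric epoxidation touches only the allylic-alcohol alkene, and the D-(−)-tartrate ligand delivers oxygen to the face that gives the (2R,3R)-epoxide, which fixes the C4–O stereocentre from which all others descend.

Step 3
Reactants: 3 (5E)-8-[(2R,3R)-3-(hydroxymethyl)-3-methyloxiran-2-yl]-6-methyloct-5-en-2-one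
Product: 4 (2S,6E)-2,6-dimethylundec-6-ene-1,2,10-triol (both epimers at the secondary carbinol)
Conditions: LiAlH4, THF, 0 °C → rt; H2O work-up
Reagents that add atoms: none
Why: Hydride opens the 2-methyl-2,3-epoxy alcohol by SN2 attack at the less substituted C3, so the C4–O bond and its configuration stay untouched, while the C8 ketone is reduced in the same flask to a carbinol whose configuration is irrelevant because step 5 erases it.

Step 4
Reactants: 4 (2S,6E)-2,6-dimethylundec-6-ene-1,2,10-triol
Product: 6 (5E)-6-methyl-9-[(2S)-2-methyloxiran-2-yl]non-5-en-2-ol, via primary tosylate 5 (not isolated)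
Conditions: TsCl, Et3N, Bu2SnO (cat.), CH2Cl2, rt; then K2CO3, MeOH, rt
Reagents that add atoms: none
Why: Stannylene-acetal catalysis directs the sulfonylation to the primary hydroxyl of the 1,2-diol and not to the isolated secondary one, and the tertiary alkoxide then closes the oxirane by a 3-exo-tet Williamson displacement at C18 with retention at C4.

Step 5
Reactants: 6 (5E)-6-methyl-9-[(2S)-2-methyloxiran-2-yl]non-5-en-2-ol
Product: 7 (5E)-6-methyl-9-[(2S)-2-methyloxiran-2-yl]non-5-en-2-one
Conditions: TPAP (cat.), NMO, 4 Å MS, CH2Cl2, rt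
Reagents that add atoms: none
Why: The Ley–Griffith oxidation is neutral and should return the C8 ketone without touching the acid-sensitive 2,2-disubstituted oxirane or the trisubstituted alkene.

Step 6
Reactants: 7 (5E)-6-methyl-9-[(2S)-2-methyloxiran-2-yl]non-5-en-2-one
Product: 9 (5E)-1-diazo-6-methyl-9-[(2S)-2-methyloxiran-2-yl]non-5-en-2-one, via trifluoroacetyl ketone 8 (not isolated)
Conditions: LiHMDS, THF, −78 °C; CF3CO2CH2CF3; aq. NH4Cl wash; MsN3, Et3N, H2O, MeCN, rt
Reagents that add atoms: methanesulfonyl azide, CS(=O)(=O)N=[N+]=[N-]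
Why: Kinetic deprotonation of the methyl ketone at C9, trifluoroacetylation and deacylative Regitz diazo transfer should place the diazo group on C9 only, under conditions that leave the oxirane and the alkene alone.

Step 7
Reactants: 10 methyl acetoacetate
Product: 11 methyl (2E)-3-{[(trifluoromethyl)sulfonyl]oxy}but-2-enoate
Conditions: Tf2O, aq. Me4NOH, hexanes, 5 °C
Reagents that add atoms: trifluoromethanesulfonic anhydride, O=S(=O)(OS(=O)(=O)C(F)(F)F)C(F)(F)F
Why: Biphasic O-sulfonylation of the acetoacetate enolate with a non-chelating tetraalkylammonium counter-ion should give the (E)-enol triflate, which carries the later C13=C14 geometry.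

Step 8
Reactants: 11 methyl (2E)-3-{[(trifluoromethyl)sulfonyl]oxy}but-2-enoate
Product: 12 methyl (2E)-3-methylpenta-2,4-dienoate
Conditions: vinylboronic acid pinacol ester, Pd(PPh3)4 (cat.), K2CO3, THF/H2O, 45 °C
Reagents that add atoms: vinylboronic acid pinacol ester, C=CB1OC(C)(C)C(C)(C)O1
Why: The Suzuki–Miyaura coupling of a β-triflyloxy enoate proceeds with retention of the alkene geometry, so the vinyl group (C11=C12) ends up trans to the ester.

Step 9
Reactants: 12 methyl (2E)-3-methylpenta-2,4-dienoate
Product: 13 methyl (2E)-5-(9-borabicyclo[3.3.1]nonan-9-yl)-3-methylpent-2-enoate (used as its solution)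
Conditions: 9-BBN dimer (slight deficit of B–H), CH2Cl2, rt
Reagents that add atoms: 9-borabicyclo[3.3.1]nonane (used as its dimer), B1C2CCCC1CCC2
Why: The Brown hydroboration with 9-BBN places boron on the terminal carbon C11 of the monosubstituted vinyl group, while the trisubstituted, ester-conjugated C13=C14 bond is inert and keeps its E geometry.

Step 10
Reactants: 9 (5E)-1-diazo-6-methyl-9-[(2S)-2-methyloxiran-2-yl]non-5-en-2-one; 13 methyl (2E)-5-(9-borabicyclo[3.3.1]nonan-9-yl)-3-methylpent-2-enoate
Product: 15 methyl (13E)-ent-18-hydroxy-8-oxo-17-norlabd-13-en-15-oate [(4S,5S,9S,10R); trans-decalin, CH2OH and side chain equatorial], via boron enolate 14 (not isolated)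
Conditions: 13 (1.2 equiv), CH2Cl2 (no THF), 0 °C → rt (−N2); MeAlCl2 (3.5 equiv), −78 °C; Et3N/MeOH, aq. Rochelle salt; DBU (cat.), CH2Cl2, rt
Reagents that add atoms: none
Why: Proposed new method: the nucleophilic diazo carbon C9 of 9 adds to the vacant boron orbital of 13, and the borate expels N2 while the primary B–C11 bond migrates to C9, which joins the two halves and, after a 1,3-shift of boron to oxygen, leaves the regiodefined C8=C9 boron enolate 14 (Hooz reaction; selective transfer of the exocyclic alkyl group from such C-bound 9-BBN borates is known from the base-induced alkylation of α-halo carbonyl compounds with B-alkyl-9-BBN reagents). MeAlCl2 then ionises the oxirane C4–O bond only as the C5=C10 π bond attacks it from the rear, and the tertiary C10 cation is captured by C9 of the enolate, the closest known reaction type being the epoxide-initiated cation–olefin polycyclisation that is terminated by a silyl enol ether. Ring A closes 6-exo-tet at the oxirane (6-endo-trig at C5=C10) and ring B closes 6-endo-trig at the enolate π bond (enol-endo), both within one chair–chair array. C4 is set by inversion at the (S)-oxirane carbon with the aluminium-bound CH2O arm equatorial, C5 and C10 by anti addition across the E-alkene (trans-decalin), and C9, whatever the enolate geometry, by DBU equilibration next to the C8 ketone to the equatorial epimer. The step needs the borane to react at the diazo carbon and not at the oxirane, which the weak Lewis acidity of a trialkylborane secures, and it needs the enolate and not the side-chain alkene to end the cascade, which the ester conjugation of C13=C14 and the six-membered transition state secure. New is only the use of the boron enolate, made in the same flask, as the terminator.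

Step 11
Reactants: 15 methyl (13E)-ent-18-hydroxy-8-oxo-17-norlabd-13-en-15-oate
Product: 16 methyl (13E)-ent-18-acetoxy-8-oxo-17-norlabd-13-en-15-oate [(4S,5S,9S,10R)]
Conditions: Ac2O, pyridine, DMAP (cat.), CH2Cl2, rt
Reagents that add atoms: acetic anhydride, CC(=O)OC(C)=O
Why: DMAP-catalysed acylation of the only hydroxyl group (primary, equatorial at C4) should be clean and touches no stereocentre.

Step 12
Reactants: 16 methyl (13E)-ent-18-acetoxy-8-oxo-17-norlabd-13-en-15-oate
Product: 18 methyl (13E)-ent-18-acetoxy-8-oxo-17-norlabda-6,13-dien-15-oate [(4S,5S,9S,10R)], via lithium enolate 17 (not isolated)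
Conditions: LDA (1.05 equiv), THF, −78 °C; PhS(Cl)=Nt-Bu, −78 °C
Reagents that add atoms: none
Why: In the Mukaiyama dehydrogenation the kinetic base removes a C7 proton (C9 is tertiary and neopentyl), the enolate is sulfenylated at C7 by the sulfinimidoyl chloride, and the adduct undergoes intramolecular syn elimination at low temperature to give the C6=C7 enone.

Step 13
Reactants: 18 methyl (13E)-ent-18-acetoxy-8-oxo-17-norlabda-6,13-dien-15-oate
Product: 19 methyl (13E)-ent-18-acetoxylabda-6,8(17),13-trien-15-oate [(4S,5S,9R,10S)], the target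
Conditions: Ph3PCH3Br, KOt-Bu, THF, 0 °C; then 18, 0 °C → rt
Reagents that add atoms: methyltriphenylphosphonium bromide, C[P+](c1ccccc1)(c1ccccc1)c1ccccc1.[Br-]
Why: The Wittig methylenation adds 1,2 to the enone carbonyl and gives the C6=C7–C8=C17 diene, and the basic ylide cannot scramble C9 because that centre already holds its thermodynamic (equatorial) configuration.

## Compound list

1 | (E)-geranylacetone | CC(C)=CCC/C(C)=C/CCC(C)=O | starting material
2 | (5E,9E)-11-hydroxy-6,10-dimethylundeca-5,9-dien-2-one | OC/C(C)=C/CC/C(C)=C/CCC(C)=O | intermediate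
3 | (5E)-8-[(2R,3R)-3-(hydroxymethyl)-3-methyloxiran-2-yl]-6-methyloct-5-en-2-one | OC[C@@]1(C)O[C@@H]1CC/C(C)=C/CCC(C)=O | intermediate
4 | (2S,6E)-2,6-dimethylundec-6-ene-1,2,10-triol (secondary carbinol epimers) | OC[C@@](C)(O)CCC/C(C)=C/CCC(C)O | intermediate
5 | (2S,6E)-2,10-dihydroxy-2,6-dimethylundec-6-en-1-yl 4-methylbenzenesulfonate | Cc1ccc(cc1)S(=O)(=O)OC[C@@](C)(O)CCC/C(C)=C/CCC(C)O | intermediate
6 | (5E)-6-methyl-9-[(2S)-2-methyloxiran-2-yl]non-5-en-2-ol | C[C@]1(CCC/C(C)=C/CCC(C)O)CO1 | intermediate
7 | (5E)-6-methyl-9-[(2S)-2-methyloxiran-2-yl]non-5-en-2-one | C[C@]1(CCC/C(C)=C/CCC(C)=O)CO1 | intermediate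
8 | (7E)-1,1,1-trifluoro-8-methyl-11-[(2S)-2-methyloxiran-2-yl]undec-7-ene-2,4-dione | C[C@]1(CCC/C(C)=C/CCC(=O)CC(=O)C(F)(F)F)CO1 | intermediate
9 | (5E)-1-diazo-6-methyl-9-[(2S)-2-methyloxiran-2-yl]non-5-en-2-one | C[C@]1(CCC/C(C)=C/CCC(=O)C=[N+]=[N-])CO1 | intermediate
10 | methyl acetoacetate | COC(=O)CC(C)=O | starting material
11 | methyl (2E)-3-{[(trifluoromethyl)sulfonyl]oxy}but-2-enoate | COC(=O)/C=C(\C)OS(=O)(=O)C(F)(F)F | intermediate
12 | methyl (2E)-3-methylpenta-2,4-dienoate | COC(=O)/C=C(\C)C=C | intermediate
13 | methyl (2E)-5-(9-borabicyclo[3.3.1]nonan-9-yl)-3-methylpent-2-enoate | COC(=O)/C=C(\C)CCB1C2CCCC1CCC2 | intermediate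
14 | methyl (2E,10E)-7-(9-borabicyclo[3.3.1]nonan-9-yloxy)-3,11-dimethyl-14-[(2S)-2-methyloxiran-2-yl]tetradeca-2,6,10-trienoate (C8=C9 geometry open) | C[C@]1(CCC/C(C)=C/CCC(OB2C3CCCC2CCC3)=CCC/C(C)=C/C(=O)OC)CO1 | intermediate
15 | methyl (13E)-ent-18-hydroxy-8-oxo-17-norlabd-13-en-15-oate (4S,5S,9S,10R) | O=C1CC[C@@H]2[C@@](C)(CO)CCC[C@@]2(C)[C@@H]1CC/C(C)=C/C(=O)OC | intermediate
16 | methyl (13E)-ent-18-acetoxy-8-oxo-17-norlabd-13-en-15-oate (4S,5S,9S,10R) | O=C1CC[C@@H]2[C@@](C)(COC(C)=O)CCC[C@@]2(C)[C@@H]1CC/C(C)=C/C(=O)OC | intermediate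
17 | lithium C7=C8 enolate of 16 | [Li+].[O-]C1=CC[C@@H]2[C@@](C)(COC(C)=O)CCC[C@@]2(C)[C@@H]1CC/C(C)=C/C(=O)OC | intermediate
18 | methyl (13E)-ent-18-acetoxy-8-oxo-17-norlabda-6,13-dien-15-oate (4S,5S,9S,10R) | O=C1C=C[C@@H]2[C@@](C)(COC(C)=O)CCC[C@@]2(C)[C@@H]1CC/C(C)=C/C(=O)OC | intermediate
19 | methyl (13E)-ent-18-acetoxylabda-6,8(17),13-trien-15-oate (4S,5S,9R,10S) | C=C1C=C[C@@H]2[C@@](C)(COC(C)=O)CCC[C@@]2(C)[C@@H]1CC/C(C)=C/C(=O)OC | target

## Step count and main risks

Total step count: 13.
Longest linear sequence: 10 (steps 1–6 and 10–13).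

Steps most likely to fail:

**Step 10.** Several processes could spoil it. A ring B–C bond of the 9-BBN cage could migrate in place of the B–C11 bond. The boron enolate could be protonated or exchanged before the oxirane ionises. A hydride shift in the opened oxirane (Meinwald rearrangement) could compete. A free C4 cation could cause partial loss of configuration.

The fallback separates the union from the ring closure and replaces the boron enolate by an isolable terminator, so that both operations are known reaction types. It sets out from 9 and 13 and returns at 15.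
- Only the boron-to-carbon coupling is run (rt, until N2 evolution ends).
- Enolate 14 is converted with N-(trimethylsilyl)imidazole into the open-chain trimethylsilyl enol ether F1 (the known enol borinate to enol silane exchange).
- F1 is purified on Et3N-deactivated silica.
- F1 is cyclised on its own with MeAlCl2 in CH2Cl2 at −78 °C, the established silyl-enol-ether-terminated epoxide bicyclisation.
- DBU equilibration then gives 15.

**Step 12.** LDA could deprotonate the acetate or the γ-positions of the enoate in competition with C7, with acyl transfer or loss of the protecting group as a result.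

The fallback avoids any enolate and builds the diene from the other end. It sets out from 16 and returns at 19.
- Wittig methylenation of the saturated ketone gives the 8(17)-ene F2.
- SeO2/t-BuOOH allylic hydroxylation of the only electron-rich alkene gives the C7 allylic alcohol F3 (either epimer serves).
- Methyl chloroformate/pyridine gives the allylic carbonate F4.
- Pd(PPh3)4 in warm THF forms the C7–C8–C17 π-allyl complex, whose β-hydride loss from C6 (palladium-catalysed elimination of allylic carbonates to 1,3-dienes) gives 19 directly.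

**Step 13.** Addition of the ylide to the hindered, cross-conjugated C8 carbonyl could be slow, and the basic ylide could cleave the acetate during the longer contact time.

The fallback is a two-stage Peterson olefination, in which a small, weakly basic nucleophile adds first and silicon then dictates where the double bond forms. It sets out from 18 and returns at 19.
- Me3SiCH2Li/CeCl3 in THF at −78 °C adds 1,2 to the ketone in preference to the esters and gives the β-hydroxysilane F5.
- Mild acid (HF·pyridine) then triggers elimination of silanol through the β-silyl-stabilised cation, which can only give the exocyclic C8=C17 bond of 19.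

## Further compounds

F1 | step 10 | methyl (2E,10E)-3,11-dimethyl-14-[(2S)-2-methyloxiran-2-yl]-7-(trimethylsilyloxy)tetradeca-2,6,10-trienoate | C[C@]1(CCC/C(C)=C/CCC(O[Si](C)(C)C)=CCC/C(C)=C/C(=O)OC)CO1
F2 | step 12 | methyl (13E)-ent-18-acetoxylabda-8(17),13-dien-15-oate | C=C1CC[C@@H]2[C@@](C)(COC(C)=O)CCC[C@@]2(C)[C@@H]1CC/C(C)=C/C(=O)OC
F3 | step 12 | methyl (13E)-ent-18-acetoxy-7-hydroxylabda-8(17),13-dien-15-oate (C7 open) | C=C1C(O)C[C@@H]2[C@@](C)(COC(C)=O)CCC[C@@]2(C)[C@@H]1CC/C(C)=C/C(=O)OC
F4 | step 12 | methyl (13E)-ent-18-acetoxy-7-(methoxycarbonyloxy)labda-8(17),13-dien-15-oate (C7 open) | C=C1C(OC(=O)OC)C[C@@H]2[C@@](C)(COC(C)=O)CCC[C@@]2(C)[C@@H]1CC/C(C)=C/C(=O)OC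
F5 | step 13 | methyl (13E)-ent-18-acetoxy-8-hydroxy-17-(trimethylsilyl)labda-6,13-dien-15-oate (C8 open) | C[Si](C)(C)CC1(O)C=C[C@@H]2[C@@](C)(COC(C)=O)CCC[C@@]2(C)[C@@H]1CC/C(C)=C/C(=O)OC
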